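Z is what you should count in the east flask, the flask asked about, followed up to 30 min.

| setting | east | north-east | flask |
|---|---|---|---|
| J | 0.40 M | 0.40 M | 0.40 M |
| Z | 1.1 equiv | 2.2 equiv | 1.10 equiv |
| Q | 0.05 mol% | 0.05 mol% | 0.05 mol% |
| temperature | 100 °C | 95 °C | 100 °C |
| remark | the very flask that is asked about, followed so far | run made earlier |  |
| time |  |  | 30 min |

| run | time / min | D / % |
|---|---|---|
| east | 4.00 | 10.0 |
| east | 10.0 | 12.1 |
| east | 20.0 | 14.3 |
| east | 30.0 | 15.3 |
| north-east | 0.833 | 10.1 |
| north-east | 2.00 | 14.5 |
| north-east | 4.00 | 18.6 |
| north-east | 6.00 | 21.7 |

(readings scatter by 0.3 percentage points)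

- dawn: change nothing and wait 30 min more
- midnight: at 30 min take out 90% of the D then present, then wait 30 min
- spring: at 30 min add Q, 100% of the amount charged, then wait 30 min
- noon: at 30 min add Z, 100% of the amount charged, then wait 30 min
- autumn: at 30 min raise the temperature by 15 K, then wait 30 min

- what is taken out of D is counted as made
- the numbers in the tables scatter by 0.3 percentage points (one standard deviation)
- additions bring no volume worth counting

1. D, in percent of the J first charged, at 30 min
2. the option that brings most further D ("none" if no option brings more than 2 percentage points) (dawn / midnight / spring / noon / autumn / none)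
3. D present, with what was taken out counted in, in percent of the J first charged, after spring
4. D present, with what was taken out counted in, in percent of the J first charged, after noon

So the first answer is a reading, 15.3%. At that reading 86.1% of the Z charged stands in the east flask. Yet D gained 10.0% in the first 4.00 min and 1 percentage point in the last 10.0 min. That slowing is far greater than the loss of Z, so I take Q to be dying.

Here is my reckoning. Let Z fall pseudo-first-order, in step with Z and live Q, and let Q die in pairs, so live Q goes as one over time. Integrated, the Z left goes as a power of time. The east readings give that power as 0.0270, the burn number: the log fraction of its present Z a flask loses each time the clock multiplies by e.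

Is one number enough? It predicts 12.4% at 10.0 min, and the reading is 12.1%. The north-east run, with twice the Z and cooler, gives 0.0288. The gap is 0.00180, and the scatter puts about 0.00191 on the east value.

Now read the options. Waiting 30 min costs a fraction 0.0186 of the Z present, so dawn gains 1.8 points. Midnight removes D, which the number does not contain, so I give it the same. Noon applies that fraction to more Z and gains 3.8 points, reaching 19.1%. Spring restarts the clock, so Z falls by the same factor again, a gain of 13 points, reaching 28.3%. That is more than the others I reckoned; autumn I leave unreckoned.

The forecast gave 15.4%, spring, 26% and 19%: "Fresh Q repeats the first run".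

The flask gives 15.2% and spring. Spring adds 13 points, reaching 28.2%; noon adds 3.9 points, reaching 19.1%; dawn and midnight add 1.8 points each; autumn adds 2.6 points.

    J + Z + Q → D + Q, rate k1*[J]*[Z]*[Q]/(1 + ([J]/sat1)) (28.8 mM, k = 593 M⁻² s⁻¹, Ea = 44.0 kJ mol⁻¹)
    2 Q → X (k = 283 M⁻¹ s⁻¹, Ea = 46.0 kJ mol⁻¹)
    (constants at 100 °C)

At 0.0270, the flask's Z at 300 min reckons to 80.9%, and the table has 80.8%. The neighbouring flask is the asked flask with 0.280 equiv of Z. The same number puts its Z at 30 min at 86.1% of its own charge, hence D at 3.89%. That neighbour holds 86% of its Z and has made 3.89% of D.

(The numbers in the tables are calculated with made-up constants; scatter was added.)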